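Labdane numbering is used (decalin C1–C10; C19 is the oxygenated carbon on C4, C20 the methyl on C10). Ring B carries its exocyclic methylene on C8 next to C9; read as a C8 ketone, its C8=C9 enol ether is the retron of a Diels–Alder reaction. Everything rests on a thermal intramolecular Diels–Alder reaction of a 2-silyloxy-1,7,9-decatriene: the diene C7=C8(OSi)–C9(side chain)=C10(Me) and a vinyl group (C5=C6) on quaternary C4, linked through C1–C3, form C5–C10 and C6–C7 in one operation, closing rings A and B and setting C5 and C10. C4 comes from a Sharpless epoxide by a siloxymethyl 1,2-shift; C19 is held as a small formyl group to steer the cycloaddition.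

Key step: step 14

Remark: (3R)-5-methoxy-3-methyl-5-oxopentanoic acid and (2R)-2-methylbutanoic acid are taken as commercial single enantiomers; intermediates carry the labdane atom numbers of the target.

Step 1
Reactants: 1 5-chloropent-1-yne
Product: 4 (E)-6-chloro-3-methylhex-2-en-1-ol, via alkenylalane 2 (not isolated), via lithium aluminate 3 (not isolated)
Conditions: Me3Al, Cp2ZrCl2 (25 mol%), CH2Cl2, rt; n-BuLi, THF/hexane, −78 °C; (CH2O)n, −78 °C to rt; 1 M HCl
Reagents that add atoms: trimethylaluminium C[Al](C)C; paraformaldehyde (formaldehyde unit) C=O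
Why: Zirconium-catalysed Negishi methylalumination is a syn carbometalation that puts the methyl group on the internal alkyne carbon, and the derived aluminate adds to formaldehyde with retention, so the trisubstituted alkene should form as the E isomer only.

Step 2
Reactants: 4 (E)-6-chloro-3-methylhex-2-en-1-ol
Product: 5 [(2S,3S)-3-(3-chloropropyl)-3-methyloxiran-2-yl]methanol
Conditions: Ti(OiPr)4 (10 mol%), L-(+)-diethyl tartrate (12 mol%), t-BuOOH, 4 Å MS, CH2Cl2, −20 °C
Reagents that add atoms: tert-butyl hydroperoxide CC(C)(C)OO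
Why: Sharpless asymmetric epoxidation: with L-(+)-tartrate the titanium-bound peroxide is delivered to the alkene face that gives the (2S,3S)-epoxide of an (E)-3,3-disubstituted allylic alcohol, the same sense as for geraniol.

Step 3
Reactants: 5 [(2S,3S)-3-(3-chloropropyl)-3-methyloxiran-2-yl]methanol
Product: 6 {[(2S,3S)-3-(3-chloropropyl)-3-methyloxiran-2-yl]methoxy}triethylsilane
Conditions: Et3SiCl, imidazole, CH2Cl2, 0 °C
Reagents that add atoms: chlorotriethylsilane CC[Si](Cl)(CC)CC
Why: Imidazole-promoted O-silylation of the primary alcohol gives the epoxy silyl ether that the rearrangement needs, and no stereocentre is touched.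

Step 4
Reactants: 6 {[(2S,3S)-3-(3-chloropropyl)-3-methyloxiran-2-yl]methoxy}triethylsilane
Product: 7 (2S)-5-chloro-2-methyl-2-[(triethylsilyloxy)methyl]pentanal
Conditions: MeAl(OC6H2-4-Br-2,6-tBu2)2 (20 mol%), CH2Cl2, −78 to −20 °C
Reagents that add atoms: none
Why: Organoaluminium-promoted rearrangement of an epoxy silyl ether (semipinacol-type 1,2-shift): the Lewis acid opens the epoxide at the tertiary carbon and the siloxymethyl group migrates anti to the leaving oxygen, so the epoxide configuration is transferred with inversion to the new quaternary carbon, the future C4.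

Step 5
Reactants: 7 (2S)-5-chloro-2-methyl-2-[(triethylsilyloxy)methyl]pentanal
Product: 8 {[(2R)-5-chloro-2-ethenyl-2-methylpentyl]oxy}triethylsilane
Conditions: Ph3PCH3Br, KN(SiMe3)2, THF, 0 °C; then 7, −78 °C to rt
Reagents that add atoms: methyltriphenylphosphonium bromide C[P+](c1ccccc1)(c1ccccc1)c1ccccc1.[Br-]
Why: Wittig methylenation turns the formyl group into the C5=C6 vinyl group, and because the aldehyde has no α-hydrogen C4 cannot epimerise.

Step 6
Reactants: 8 {[(2R)-5-chloro-2-ethenyl-2-methylpentyl]oxy}triethylsilane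
Product: 9 {[(2R)-2-ethenyl-5-iodo-2-methylpentyl]oxy}triethylsilane
Conditions: NaI, acetone, reflux
Reagents that add atoms: sodium iodide [Na+].[I-]
Why: Finkelstein halide exchange (SN2 at the primary carbon, driven by precipitation of NaCl) gives the iodide needed for a clean iodine–lithium exchange.

Step 7
Reactants: 10 (3R)-5-methoxy-3-methyl-5-oxopentanoic acid
Product: 11 methyl (3R)-5-hydroxy-3-methylpentanoate
Conditions: BH3·SMe2, THF, −10 °C to rt; H2O
Reagents that add atoms: none
Why: Borane reduces the free carboxylic acid (through an acyloxyborane) much faster than the methyl ester, so only the acid arm becomes the primary alcohol and the preset C13 centre is untouched.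

Step 8
Reactants: 11 methyl (3R)-5-hydroxy-3-methylpentanoate
Product: 12 methyl (3S)-5-iodo-3-methylpentanoate
Conditions: I2, PPh3, imidazole, CH2Cl2, 0 °C to rt
Reagents that add atoms: iodine II
Why: Appel-type iodination (Garegg–Samuelsson conditions) of the primary alcohol through an alkoxyphosphonium ion, run at once so that the hydroxy ester does not lactonise.

Step 9
Reactants: 12 methyl (3S)-5-iodo-3-methylpentanoate; 13 pentane-2,4-dione
Product: 14 methyl (3R)-6-acetyl-3-methyl-7-oxooctanoate
Conditions: K2CO3, acetone, reflux (13 in excess)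
Reagents that add atoms: none
Why: C-Alkylation of the potassium enolate of a 1,3-diketone with a primary iodide (SN2) attaches the side chain to the future C9.

Step 10
Reactants: 14 methyl (3R)-6-acetyl-3-methyl-7-oxooctanoate
Product: 15 methyl (3R,6E)-6-acetyl-3-methyl-7-{[(trifluoromethyl)sulfonyl]oxy}oct-6-enoate
Conditions: Tf2O, aq. Me4NOH, toluene, 5 °C
Reagents that add atoms: trifluoromethanesulfonic anhydride O=S(=O)(OS(=O)(=O)C(F)(F)F)C(F)(F)F
Why: Stereoselective O-sulfonylation of a 1,3-dicarbonyl enolate: the non-chelated tetramethylammonium enolate should react from its extended form and place the triflate trans to the remaining acetyl group (E), whereas a chelated lithium enolate would give the Z isomer.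

Step 11
Reactants: 9 {[(2R)-2-ethenyl-5-iodo-2-methylpentyl]oxy}triethylsilane; 15 methyl (3R,6E)-6-acetyl-3-methyl-7-{[(trifluoromethyl)sulfonyl]oxy}oct-6-enoate
Product: 19 methyl (3R,6E,11R)-6-acetyl-11-(hydroxymethyl)-3,7,11-trimethyltrideca-6,12-dienoate, via alkyllithium 16 (not isolated), via alkylzinc chloride 17 (not isolated), via silyl ether enone 18 (not isolated)
Conditions: 9, t-BuLi (2 equiv), Et2O/pentane, −78 °C; ZnCl2, THF, −78 to 0 °C; 15, PdCl2(dppf) (5 mol%), THF, rt; then PPTS, MeOH, rt
Reagents that add atoms: none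
Why: Iodine–lithium exchange at −78 °C (a polar process, so the hex-5-enyl system should not cyclise), transmetalation to zinc and a stereoretentive Negishi coupling at the activated enol triflate should join the fragments with the C1 tether trans to the acetyl group, and mild acid methanolysis then frees the C19 alcohol.

Step 12
Reactants: 19 methyl (3R,6E,11R)-6-acetyl-11-(hydroxymethyl)-3,7,11-trimethyltrideca-6,12-dienoate
Product: 20 methyl (3R,6E,11R)-6-acetyl-11-formyl-3,7,11-trimethyltrideca-6,12-dienoate
Conditions: Dess–Martin periodinane, CH2Cl2, rt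
Reagents that add atoms: none
Why: Dess–Martin oxidation converts the neopentyl primary alcohol into the non-enolisable C19 aldehyde without touching the enone or the ester.

Step 13
Reactants: 20 methyl (3R,6E,11R)-6-acetyl-11-formyl-3,7,11-trimethyltrideca-6,12-dienoate
Product: 21 methyl (3R,6E,11R)-6-{1-[(tert-butyldimethylsilyl)oxy]ethenyl}-11-formyl-3,7,11-trimethyltrideca-6,12-dienoate
Conditions: t-BuMe2SiOTf, Et3N, CH2Cl2, −78 to 0 °C
Reagents that add atoms: tert-butyldimethylsilyl trifluoromethanesulfonate CC(C)(C)[Si](C)(C)OS(=O)(=O)C(F)(F)F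
Why: Soft enolisation (silyl triflate and tertiary amine) silylates the methyl ketone on its kinetic methyl side to the cross-conjugated 2-silyloxy diene, while the ester and the aldehyde, which has no α-hydrogen, stay unchanged.

Step 14
Reactants: 21 methyl (3R,6E,11R)-6-{1-[(tert-butyldimethylsilyl)oxy]ethenyl}-11-formyl-3,7,11-trimethyltrideca-6,12-dienoate
Product: 22 methyl (3R)-5-[(4aS,5R,8aR)-2-{[tert-butyl(dimethyl)silyl]oxy}-5-formyl-5,8a-dimethyl-3,4,4a,5,6,7,8,8a-octahydronaphthalen-1-yl]-3-methylpentanoate
Conditions: toluene (5 mM), BHT, Et3N (trace), sealed tube, 180 °C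
Reagents that add atoms: none
Why: Thermal type 1 intramolecular Diels–Alder reaction of a 2-silyloxy-1,7,9-decatriene, a concerted suprafacial [4+2] cycloaddition in which the C7=C8–C9=C10 diene and the C5=C6 vinyl group form the C6–C7 and C5–C10 bonds together. Ring B closes as the new cyclohexene and ring A closes at the same time through the C1–C3 tether and C4, both as six-membered rings in the fused (type 1) mode. C10 and C5 are set relative to each other by the E geometry of the C9=C10 bond (tether outside, methyl inside) and a chair-like anti transition state, which should give the trans ring fusion because the syn arrangement presses the C9 side chain and the C8 silyloxy group against the tether. Their sense relative to the preset C4 centre is controlled by the two free substituents of C4: the small planar formyl group should take the position syn to the inside C10 methyl group and the larger methyl group the outside position, which is the C19-axial, C18-equatorial arrangement of the target. The step therefore needs facial selectivity with respect to C4 and anti (trans-fusion) selectivity; the first rests on the size difference between CHO and CH3 (A values about 0.7 against 1.7 kcal/mol), the second on the substitution at C8 and C9. The resulting silyl enol ether marks C8 for the later ketone and leaves C9 correctable by equilibration.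

Step 15
Reactants: 22 methyl (3R)-5-[(4aS,5R,8aR)-2-{[tert-butyl(dimethyl)silyl]oxy}-5-formyl-5,8a-dimethyl-3,4,4a,5,6,7,8,8a-octahydronaphthalen-1-yl]-3-methylpentanoate
Product: 24 methyl (3R)-5-[(1S,4aS,5R,8aR)-5-(hydroxymethyl)-5,8a-dimethyl-2-oxodecahydronaphthalen-1-yl]-3-methylpentanoate, via silyl enol ether alcohol 23 (not isolated)
Conditions: LiAlH(OtBu)3, THF, 0 °C; then 1 M HCl, THF, rt
Reagents that add atoms: none
Why: Chemoselective hydride reduction of the aldehyde (ester and silyl enol ether inert) and acid hydrolysis of the silyl enol ether should give the C8 ketone, and acid-catalysed enolisation equilibrates C9 to the isomer with the side chain equatorial and cis to the C10 methyl group, the configuration of the target.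

Step 16
Reactants: 24 methyl (3R)-5-[(1S,4aS,5R,8aR)-5-(hydroxymethyl)-5,8a-dimethyl-2-oxodecahydronaphthalen-1-yl]-3-methylpentanoate; 25 (2R)-2-methylbutanoic acid
Product: 26 methyl (3R)-5-[(1S,4aS,5R,8aR)-5,8a-dimethyl-5-({[(2R)-2-methylbutanoyl]oxy}methyl)-2-oxodecahydronaphthalen-1-yl]-3-methylpentanoate
Conditions: DCC, DMAP (cat.), CH2Cl2, 0 °C to rt
Reagents that add atoms: none
Why: Steglich esterification acylates the hindered neopentyl C19 alcohol under conditions that should not racemise the α-stereocentre of the acid.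

Step 17
Reactants: 26 methyl (3R)-5-[(1S,4aS,5R,8aR)-5,8a-dimethyl-5-({[(2R)-2-methylbutanoyl]oxy}methyl)-2-oxodecahydronaphthalen-1-yl]-3-methylpentanoate
Product: 27 methyl (3R)-5-[(1R,4aS,5R,8aS)-5,8a-dimethyl-2-methylidene-5-({[(2R)-2-methylbutanoyl]oxy}methyl)decahydronaphthalen-1-yl]-3-methylpentanoate
Conditions: Zn, CH2Br2, TiCl4, THF/CH2Cl2, 0 °C to rt
Reagents that add atoms: dibromomethane BrCBr
Why: Lombardo methylenation (a non-basic titanium–zinc methylene reagent) should convert the hindered C8 ketone into the exocyclic methylene without epimerising C9 and without attacking either ester.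

Step 18
Reactants: 27 methyl (3R)-5-[(1R,4aS,5R,8aS)-5,8a-dimethyl-2-methylidene-5-({[(2R)-2-methylbutanoyl]oxy}methyl)decahydronaphthalen-1-yl]-3-methylpentanoate
Product: 28 (3R)-5-[(1R,4aS,5R,8aS)-5,8a-dimethyl-2-methylidene-5-({[(2R)-2-methylbutanoyl]oxy}methyl)decahydronaphthalen-1-yl]-3-methylpentanoic acid (CNP0365997.1)
Conditions: LiOH, THF/MeOH/H2O, 0 °C; then 1 M HCl to pH 3
Reagents that add atoms: lithium hydroxide [Li+].[OH-]
Why: Saponification (acyl–oxygen cleavage) of the unhindered methyl ester should be much faster than that of the α-branched ester of the neopentyl C19 alcohol, so the C15 acid is freed selectively.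

Compound list
1 | 5-chloropent-1-yne | C#CCCCCl | starting material
2 | (E)-(5-chloro-2-methylpent-1-en-1-yl)dimethylalane | C[Al](C)/C=C(\C)CCCCl | intermediate (not isolated)
3 | lithium butyl[(E)-5-chloro-2-methylpent-1-en-1-yl]dimethylaluminate | [Li+].CCCC[Al-](C)(C)/C=C(\C)CCCCl | intermediate (not isolated)
4 | (E)-6-chloro-3-methylhex-2-en-1-ol | OC/C=C(\C)CCCCl | intermediate
5 | [(2S,3S)-3-(3-chloropropyl)-3-methyloxiran-2-yl]methanol | ClCCC[C@]1(C)O[C@H]1CO | intermediate
6 | {[(2S,3S)-3-(3-chloropropyl)-3-methyloxiran-2-yl]methoxy}triethylsilane | ClCCC[C@]1(C)O[C@H]1CO[Si](CC)(CC)CC | intermediate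
7 | (2S)-5-chloro-2-methyl-2-[(triethylsilyloxy)methyl]pentanal | ClCCC[C@@](C)(CO[Si](CC)(CC)CC)C=O | intermediate
8 | {[(2R)-5-chloro-2-ethenyl-2-methylpentyl]oxy}triethylsilane | ClCCC[C@@](C)(CO[Si](CC)(CC)CC)C=C | intermediate
9 | {[(2R)-2-ethenyl-5-iodo-2-methylpentyl]oxy}triethylsilane | ICCC[C@@](C)(CO[Si](CC)(CC)CC)C=C | intermediate
10 | (3R)-5-methoxy-3-methyl-5-oxopentanoic acid | OC(=O)C[C@@H](C)CC(=O)OC | starting material
11 | methyl (3R)-5-hydroxy-3-methylpentanoate | OCC[C@@H](C)CC(=O)OC | intermediate
12 | methyl (3S)-5-iodo-3-methylpentanoate | ICC[C@@H](C)CC(=O)OC | intermediate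
13 | pentane-2,4-dione | CC(=O)CC(C)=O | starting material
14 | methyl (3R)-6-acetyl-3-methyl-7-oxooctanoate | CC(=O)C(CC[C@@H](C)CC(=O)OC)C(C)=O | intermediate
15 | methyl (3R,6E)-6-acetyl-3-methyl-7-{[(trifluoromethyl)sulfonyl]oxy}oct-6-enoate | CC(=O)/C(CC[C@@H](C)CC(=O)OC)=C(\C)OS(=O)(=O)C(F)(F)F | intermediate
16 | [(4R)-4-ethenyl-4-methyl-5-(triethylsilyloxy)pentyl]lithium | [Li]CCC[C@@](C)(CO[Si](CC)(CC)CC)C=C | intermediate (not isolated)
17 | chloro[(4R)-4-ethenyl-4-methyl-5-(triethylsilyloxy)pentyl]zinc | Cl[Zn]CCC[C@@](C)(CO[Si](CC)(CC)CC)C=C | intermediate (not isolated)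
18 | methyl (3R,6E,11R)-6-acetyl-3,7,11-trimethyl-11-[(triethylsilyloxy)methyl]trideca-6,12-dienoate | CC(=O)/C(CC[C@@H](C)CC(=O)OC)=C(\C)CCC[C@@](C)(CO[Si](CC)(CC)CC)C=C | intermediate (not isolated)
19 | methyl (3R,6E,11R)-6-acetyl-11-(hydroxymethyl)-3,7,11-trimethyltrideca-6,12-dienoate | CC(=O)/C(CC[C@@H](C)CC(=O)OC)=C(\C)CCC[C@@](C)(CO)C=C | intermediate
20 | methyl (3R,6E,11R)-6-acetyl-11-formyl-3,7,11-trimethyltrideca-6,12-dienoate | CC(=O)/C(CC[C@@H](C)CC(=O)OC)=C(\C)CCC[C@@](C)(C=O)C=C | intermediate
21 | methyl (3R,6E,11R)-6-{1-[(tert-butyldimethylsilyl)oxy]ethenyl}-11-formyl-3,7,11-trimethyltrideca-6,12-dienoate | C=C(O[Si](C)(C)C(C)(C)C)/C(CC[C@@H](C)CC(=O)OC)=C(\C)CCC[C@@](C)(C=O)C=C | intermediate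
22 | methyl (3R)-5-[(4aS,5R,8aR)-2-{[tert-butyl(dimethyl)silyl]oxy}-5-formyl-5,8a-dimethyl-3,4,4a,5,6,7,8,8a-octahydronaphthalen-1-yl]-3-methylpentanoate | C1(CC[C@@H](C)CC(=O)OC)=C(O[Si](C)(C)C(C)(C)C)CC[C@@H]2[C@](C)(C=O)CCC[C@@]12C | intermediate
23 | methyl (3R)-5-[(4aS,5R,8aR)-2-{[tert-butyl(dimethyl)silyl]oxy}-5-(hydroxymethyl)-5,8a-dimethyl-3,4,4a,5,6,7,8,8a-octahydronaphthalen-1-yl]-3-methylpentanoate | C1(CC[C@@H](C)CC(=O)OC)=C(O[Si](C)(C)C(C)(C)C)CC[C@@H]2[C@](C)(CO)CCC[C@@]12C | intermediate (not isolated)
24 | methyl (3R)-5-[(1S,4aS,5R,8aR)-5-(hydroxymethyl)-5,8a-dimethyl-2-oxodecahydronaphthalen-1-yl]-3-methylpentanoate | O=C1CC[C@@H]2[C@](C)(CO)CCC[C@@]2(C)[C@@H]1CC[C@@H](C)CC(=O)OC | intermediate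
25 | (2R)-2-methylbutanoic acid | CC[C@@H](C)C(=O)O | starting material
26 | methyl (3R)-5-[(1S,4aS,5R,8aR)-5,8a-dimethyl-5-({[(2R)-2-methylbutanoyl]oxy}methyl)-2-oxodecahydronaphthalen-1-yl]-3-methylpentanoate | O=C1CC[C@@H]2[C@](C)(COC(=O)[C@H](C)CC)CCC[C@@]2(C)[C@@H]1CC[C@@H](C)CC(=O)OC | intermediate
27 | methyl (3R)-5-[(1R,4aS,5R,8aS)-5,8a-dimethyl-2-methylidene-5-({[(2R)-2-methylbutanoyl]oxy}methyl)decahydronaphthalen-1-yl]-3-methylpentanoate | C=C1CC[C@@H]2[C@](C)(COC(=O)[C@H](C)CC)CCC[C@@]2(C)[C@@H]1CC[C@@H](C)CC(=O)OC | intermediate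
28 | (3R)-5-[(1R,4aS,5R,8aS)-5,8a-dimethyl-2-methylidene-5-({[(2R)-2-methylbutanoyl]oxy}methyl)decahydronaphthalen-1-yl]-3-methylpentanoic acid (CNP0365997.1) | C=C1CC[C@@H]2[C@](C)(COC(=O)[C@H](C)CC)CCC[C@@]2(C)[C@@H]1CC[C@@H](C)CC(=O)O | target

Total step count: 18. Longest linear sequence: 14 steps (steps 1–6 and 11–18, from 1); the side-chain branch (steps 7–10) joins at step 11.

Steps most likely to fail

1. Step 14 (key cycloaddition). At 180 °C the slow cycloaddition of the unactivated vinyl group may be overtaken by a 1,5-hydrogen shift from the C20 methyl group into the diene, by loss of the silyl enol ether or by reaction at the formyl group, and the facial preference may erode at that temperature. Fallback: thermal activation is replaced by metal catalysis, the rhodium-catalysed intramolecular diene–ene [4+2] cycloaddition ([RhCl(cyclooctene)2]2, P[OCH(CF3)2]3, THF, 55 °C). It runs through oxidative cyclisation and reductive elimination at a temperature where these side reactions should be slow. It sets out from 21 and comes back at 22, and it makes no new compound (F0).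

2. Step 10 (enol triflate geometry). The enolate of the symmetric diketone may be sulfonylated with poor E/Z control, or the triflate may isomerise, so that the tether ends up cis to the acetyl group and cannot reach the trans-fused transition state. Fallback: the tetrasubstituted alkene is built by a stereospecific syn carbocupration instead. It sets out from 9 (through 16, made as in step 11) and from 12, and it comes back at 18. Alkyllithium 16 is converted with CuBr·SMe2 (THF, −78 °C) into [(4R)-4-ethenyl-4-methyl-5-(triethylsilyloxy)pentyl]copper F2, which adds syn across N-methoxy-N-methylbut-2-ynamide F1 (from but-2-ynoic acid, N,O-dimethylhydroxylamine hydrochloride, EDC and Et3N) to give the alkenylcopper adduct F3. Iodine at −78 °C should give, with retention, (2Z,7R)-7-ethenyl-2-iodo-N-methoxy-N,3,7-trimethyl-8-(triethylsilyloxy)oct-2-enamide F4. MeMgBr (THF, −20 °C) converts this Weinreb amide into (3Z,8R)-8-ethenyl-3-iodo-4,8-dimethyl-9-(triethylsilyloxy)non-3-en-2-one F5. Negishi coupling of F5 with iodo[(3S)-5-methoxy-3-methyl-5-oxopentyl]zinc F6 (from 12, Zn, LiCl, THF) under PdCl2(dppf) should give 18, and PPTS in MeOH then gives 19 as in step 11.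

3. Step 18 (selective ester cleavage). Hydroxide may also cleave the 2-methylbutanoate, so that the C19 ester is lost together with the methyl ester. Fallback: the methyl ester is cleaved at the alkyl–oxygen bond instead, with LiI in refluxing ethyl acetate followed by dilute HCl. Iodide attacks the methyl group by SN2, a path closed to the ester of the neopentyl C19 carbon. It sets out from 27 and comes back at 28, and it makes no new compound (F0).

Further compounds
F0 | step 14 | none | none
F1 | step 10 | N-methoxy-N-methylbut-2-ynamide | CC#CC(=O)N(C)OC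
F2 | step 10 | [(4R)-4-ethenyl-4-methyl-5-(triethylsilyloxy)pentyl]copper | [Cu]CCC[C@@](C)(CO[Si](CC)(CC)CC)C=C
F3 | step 10 | {(1Z,6R)-6-ethenyl-1-[methoxy(methyl)carbamoyl]-2,6-dimethyl-7-(triethylsilyloxy)hept-1-en-1-yl}copper (alkenylcopper adduct) | CON(C)C(=O)/C([Cu])=C(\C)CCC[C@@](C)(CO[Si](CC)(CC)CC)C=C
F4 | step 10 | (2Z,7R)-7-ethenyl-2-iodo-N-methoxy-N,3,7-trimethyl-8-(triethylsilyloxy)oct-2-enamide | CON(C)C(=O)/C(I)=C(\C)CCC[C@@](C)(CO[Si](CC)(CC)CC)C=C
F5 | step 10 | (3Z,8R)-8-ethenyl-3-iodo-4,8-dimethyl-9-(triethylsilyloxy)non-3-en-2-one | CC(=O)/C(I)=C(\C)CCC[C@@](C)(CO[Si](CC)(CC)CC)C=C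
F6 | step 10 | iodo[(3S)-5-methoxy-3-methyl-5-oxopentyl]zinc | I[Zn]CC[C@@H](C)CC(=O)OC
F0 | step 18 | none | none
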